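**Retrosynthetic overview**
1. The last C–C bonds made are the two C3'–CO2H bonds of units B and C. They are formed together on a C–B–A trimer in which both inter-unit linkers are still 2-substituted acrylates. The carbon dioxide radical anion from formate, a carboxyl-anion synthon, adds to the electrophilic acrylate CH2, and hydrogen-atom transfer then sets each C2'.
2. The trimer comes from two esterifications of neopentyl C15–OH groups by one acrylic acid monomer. Unit A is made from the same monomer by the same formate addition followed by MeI.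
3. The monomer comes from the drimane C11–OH and the Morita–Baylis–Hillman carbonate of methyl glyoxylate and allyl acrylate. A catalytic asymmetric SN2'/SN2' etherification sets C1'.
4. The drimane comes from (2E,6E)-farnesyl acetate by allylic oxidation, asymmetric epoxidation and one radical cascade. The cascade closes ring A first and ring B second and leaves the exocyclic alkene, and the C3 oxygen is then removed. All rings are made before any fragment coupling.

Labels: drimane numbering is used (C11 = CH2O on C9, C12 = exocyclic CH2 on C8, C15 = 4α-CH2O). Every drimane unit has 4β-CH3, 5α-H, 9α-H and 10β-CH3. The isocitrate carbons are C1' (O-bearing), C2' and C3'. Unit A carries the free C2' acid, unit B is the middle unit and unit C carries the free C15–OH. TBS = tert-butyldimethylsilyl.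

Assumption: hydroquinidine 1,4-phthalazinediyl diether is taken to favour the (1'R) ether in step 10; its pseudoenantiomer (the hydroquinine diether) is equally available, and the two C1' epimers are separable diastereomers.

Step 1
Reactants: 1 (2E,6E)-farnesyl acetate
Product: 2 (2E,6E,10E)-12-hydroxyfarnesyl acetate
Conditions: SeO2 (10 mol%), salicylic acid (10 mol%), t-BuOOH (3.5 equiv), CH2Cl2, 0 °C to rt
Reagents that add atoms: tert-butyl hydroperoxide, CC(C)(C)OO
Why: Catalytic SeO2 allylic oxidation (ene reaction then [2,3]-shift) attacks the most electron-rich terminal alkene and only its E-methyl group, so the future C15 oxygen is in place before any ring exists and no stereocentre is formed.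

Step 2
Reactants: 2 (2E,6E,10E)-12-hydroxyfarnesyl acetate
Product: 3 (2E,6E,10S,11S)-10,11-epoxy-12-hydroxyfarnesyl acetate
Conditions: Ti(OiPr)4 (10 mol%), L-(+)-diethyl tartrate (12 mol%), t-BuOOH, 4 Å MS, CH2Cl2, −20 °C
Reagents that add atoms: tert-butyl hydroperoxide, CC(C)(C)OO
Why: Sharpless asymmetric epoxidation touches only the alkene of the allylic alcohol, and the L-(+)-tartrate ligand delivers oxygen to the face that gives the (10S,11S) epoxide, whose C10 becomes the controlling (3S) centre of the drimane.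

Step 3
Reactants: 3 (2E,6E,10S,11S)-10,11-epoxy-12-hydroxyfarnesyl acetate
Product: 4 (2E,6E,10S,11S)-10,11-epoxy-12-(TBS-oxy)farnesyl acetate
Conditions: TBSCl (1.2 equiv), imidazole (2.5 equiv), DMF, 0 °C to rt
Reagents that add atoms: tert-butyldimethylsilyl chloride, CC(C)(C)[Si](C)(C)Cl
Why: Standard silylation of the primary alcohol blocks loss of the oxygen next to the radical formed in step 4 and later serves as the only hydroxyl protecting group of the route.

Step 4
Reactants: 4 (2E,6E,10S,11S)-10,11-epoxy-12-(TBS-oxy)farnesyl acetate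
Product: 5 3β-hydroxy-15-(TBS-oxy)drim-8(12)-en-11-yl acetate
Conditions: Cp2TiCl2 (2.5 equiv), Mn dust (8 equiv), degassed THF, rt; aq NaH2PO4 work-up
Reagents that add atoms: none
Why: In this titanocene-mediated radical epoxypolyene cyclisation Cp2TiCl (trivalent titanium) opens the epoxide to the tertiary C4 radical, which closes ring A and then ring B by two 6-endo additions through a chair–chair array ordered by the equatorial C3–O–Ti group (this sets C4, C5, C10 and C9, the larger CH2OTBS taking the equatorial 4α site away from the C10 methyl), and the C8 radical is trapped by a second Cp2TiCl and loses a methyl hydrogen to leave the exocyclic alkene.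

Step 5
Reactants: 5 3β-hydroxy-15-(TBS-oxy)drim-8(12)-en-11-yl acetate
Product: 6 3β-(phenoxythiocarbonyloxy)-15-(TBS-oxy)drim-8(12)-en-11-yl acetate
Conditions: PhOC(S)Cl (2 equiv), pyridine (4 equiv), 4-(dimethylamino)pyridine (20 mol%), CH2Cl2, rt
Reagents that add atoms: O-phenyl chlorothionoformate, S=C(Cl)Oc1ccccc1
Why: Nucleophile-catalysed thioacylation of the only free hydroxyl gives the thionocarbonate needed for radical deoxygenation, with no change at any stereocentre.

Step 6
Reactants: 6 3β-(phenoxythiocarbonyloxy)-15-(TBS-oxy)drim-8(12)-en-11-yl acetate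
Product: 7 15-(TBS-oxy)drim-8(12)-en-11-yl acetate
Conditions: Bu3SnH (2 equiv), 2,2'-azobis(2-methylpropionitrile) (20 mol%), toluene, 90 °C
Reagents that add atoms: none
Why: In the Barton–McCombie deoxygenation the stannyl radical adds to C=S and the released secondary C3 radical is reduced by Bu3SnH, which erases the no longer needed C3 centre without touching the remote exocyclic alkene.

Step 7
Reactants: 7 15-(TBS-oxy)drim-8(12)-en-11-yl acetate
Product: 8 15-(TBS-oxy)drim-8(12)-en-11-ol
Conditions: K2CO3 (20 mol%), MeOH, rt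
Reagents that add atoms: none
Why: Base-catalysed transesterification removes the acetate while the silyl ether and the alkene are inert, leaving C11–OH as the only free hydroxyl.

Step 8
Reactants: 9 methyl glyoxylate; 10 allyl acrylate
Product: 11 4-allyl 1-methyl 2-hydroxy-3-methylidenebutanedioate (racemic)
Conditions: 1,4-diazabicyclo[2.2.2]octane (20 mol%), 1,4-dioxane, rt
Reagents that add atoms: none
Why: The Morita–Baylis–Hillman reaction of the very electrophilic glyoxylate aldehyde gives the C1'–C2' bond with the C1' and C2' carboxyls already differentiated, and the racemic carbinol centre is reset in step 10.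

Step 9
Reactants: 11 4-allyl 1-methyl 2-hydroxy-3-methylidenebutanedioate (racemic)
Product: 12 4-allyl 1-methyl 2-(tert-butoxycarbonyloxy)-3-methylidenebutanedioate (racemic)
Conditions: Boc2O (1.2 equiv), 4-(dimethylamino)pyridine (10 mol%), CH2Cl2, 0 °C
Reagents that add atoms: di-tert-butyl dicarbonate, CC(C)(C)OC(=O)OC(=O)OC(C)(C)C
Why: O-acylation turns the hydroxyl into a carbonate leaving group that releases its own base (tert-butoxide) in the next step.

Step 10
Reactants: 8 15-(TBS-oxy)drim-8(12)-en-11-ol; 12 4-allyl 1-methyl 2-(tert-butoxycarbonyloxy)-3-methylidenebutanedioate (racemic)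
Product: 13 4-allyl 1-methyl (2R)-2-{[15-(TBS-oxy)drim-8(12)-en-11-yl]oxy}-3-methylidenebutanedioate
Conditions: hydroquinidine 1,4-phthalazinediyl diether (20 mol%), 12 (2 equiv), 4 Å MS, toluene, 30 °C
Reagents that add atoms: none
Why: Proposed new method: the tertiary amine adds SN2' to 12 and expels CO2 and tert-butoxide, the butoxide deprotonates the β-branched primary alcohol 8, and the alkoxide attacks the planar allylic ammonium ion SN2' at the carbon bearing CO2Me inside the chiral pocket, so racemic 12 converges on the (1'R) ether and any (1'S) epimer is a separable diastereomer; the closest known reaction type is the cinchona-alkaloid-catalysed asymmetric allylic substitution of Morita–Baylis–Hillman carbonates by oxygen nucleophiles.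

Step 11
Reactants: 13 4-allyl 1-methyl (2R)-2-{[15-(TBS-oxy)drim-8(12)-en-11-yl]oxy}-3-methylidenebutanedioate
Product: 14 (3R)-4-methoxy-2-methylidene-4-oxo-3-{[15-(TBS-oxy)drim-8(12)-en-11-yl]oxy}butanoic acid
Conditions: Pd(PPh3)4 (5 mol%), N-methylaniline (3 equiv), THF, rt
Reagents that add atoms: none
Why: In this Tsuji–Trost deallylation zerovalent palladium ionises only the allyl ester (the alkoxide of the allylic ether is no leaving group) and the weakly nucleophilic aniline traps the allyl cation without adding to the acrylate.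

Step 12
Reactants: 13 4-allyl 1-methyl (2R)-2-{[15-(TBS-oxy)drim-8(12)-en-11-yl]oxy}-3-methylidenebutanedioate; 15 potassium formate
Product: 17 2-allyl 1,3-dimethyl (1R,2S)-1-{[15-(TBS-oxy)drim-8(12)-en-11-yl]oxy}propane-1,2,3-tricarboxylate, via potassium carboxylate 16 (not isolated)
Conditions: 15 (5 equiv), 1,2,3,5-tetrakis(carbazol-9-yl)-4,6-dicyanobenzene (2 mol%), 2,4,6-triisopropylbenzenethiol (20 mol%), DMSO–THF, 450 nm LED, 15 °C; then MeI (8 equiv), rt
Reagents that add atoms: methyl iodide, CI
Why: Proposed new method: the thiyl radical abstracts the formyl hydrogen of formate, the carbon dioxide radical anion (a nucleophilic carboxyl synthon) adds to the electrophilic acrylate CH2 (Giese addition) far faster than to the unactivated alkenes, the tertiary C2' radical, held with C1'–H eclipsing the ester to avoid A(1,3) strain, takes hydrogen from the bulky thiol on the face opposite the C1' CO2Me group to give the (1'R,2'S) anti isomer, and the carboxylate is then alkylated by MeI; the closest known reaction types are the thiol-catalysed photochemical hydrocarboxylation of acrylates by formate and the anti-selective hydrogen-atom transfer to β-alkoxy ester radicals.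

Step 13
Reactants: 17 2-allyl 1,3-dimethyl (1R,2S)-1-{[15-(TBS-oxy)drim-8(12)-en-11-yl]oxy}propane-1,2,3-tricarboxylate
Product: 18 2-allyl 1,3-dimethyl (1R,2S)-1-{[15-hydroxydrim-8(12)-en-11-yl]oxy}propane-1,2,3-tricarboxylate (unit A alcohol)
Conditions: HF·pyridine, excess pyridine, THF, 0 °C to rt
Reagents that add atoms: none
Why: Fluoride-driven Si–O cleavage under buffered conditions frees C15–OH and leaves esters, exocyclic alkene and both isocitrate centres untouched.

Step 14
Reactants: 14 (3R)-4-methoxy-2-methylidene-4-oxo-3-{[15-(TBS-oxy)drim-8(12)-en-11-yl]oxy}butanoic acid; 18 unit A alcohol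
Product: 19 TBS-protected dimer B–A (C15–O of 18 acylated by 14)
Conditions: 2-methyl-6-nitrobenzoic anhydride (1.4 equiv), 4-(dimethylamino)pyridine (0.5 equiv), Et3N (3 equiv), CH2Cl2, rt
Reagents that add atoms: none
Why: Shiina mixed-anhydride esterification acylates the neopentyl alcohol, helped by the flat sp2 α-carbon of the acid, which also means that there is no stereocentre next to the activated acyl group to epimerise.

Step 15
Reactants: 19 TBS-protected dimer B–A
Product: 20 dimer B–A alcohol (free C15–OH on unit B)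
Conditions: HF·pyridine, excess pyridine, THF, 0 °C to rt
Reagents that add atoms: none
Why: The same buffered fluoride desilylation as in step 13 applies, and the acrylate linker and the allyl ester are inert to it.

Step 16
Reactants: 14 (3R)-4-methoxy-2-methylidene-4-oxo-3-{[15-(TBS-oxy)drim-8(12)-en-11-yl]oxy}butanoic acid; 20 dimer B–A alcohol
Product: 21 TBS-protected trimer C–B–A bis-acrylate
Conditions: 2-methyl-6-nitrobenzoic anhydride (1.4 equiv), 4-(dimethylamino)pyridine (0.5 equiv), Et3N (3 equiv), CH2Cl2, rt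
Reagents that add atoms: none
Why: A second Shiina esterification with the same monomer acid adds unit C, again with no epimerisable centre α to the acyl donor.

Step 17
Reactants: 21 TBS-protected trimer C–B–A bis-acrylate; 15 potassium formate
Product: 22 trimer diacid (both linkers now (1'R,2'S)-isocitrates with free CH2CO2H; allyl ester on unit A; TBS on unit C)
Conditions: 15 (10 equiv), 1,2,3,5-tetrakis(carbazol-9-yl)-4,6-dicyanobenzene (2 mol%), 2,4,6-triisopropylbenzenethiol (30 mol%), DMSO–THF, 450 nm LED, 15 °C; aq KHSO4 work-up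
Reagents that add atoms: none
Why: Proposed new method: the reaction of step 12 is run on both inter-unit acrylates in one flask, so two C3'–CO2H bonds form by Giese addition of the carbon dioxide radical anion to the two electrophilic CH2 termini, both C2' centres are set (S) by thiol hydrogen-atom transfer anti to the neighbouring C1' CO2Me group, and the acids appear unprotected exactly where the target has them; the closest known reaction types are the formate-based photochemical hydrocarboxylation of acrylates and A(1,3)-controlled hydrogen-atom transfer to β-alkoxy ester radicals.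

Step 18
Reactants: 22 trimer diacid
Product: 23 trimer triacid 15-O-TBS ether
Conditions: Pd(PPh3)4 (5 mol%), N-methylaniline (3 equiv), THF, rt
Reagents that add atoms: none
Why: Tsuji–Trost deallylation by zerovalent palladium frees the C2' acid of unit A under neutral conditions that cannot epimerise C1' or C2' or cleave the other five esters.

Step 19
Reactants: 23 trimer triacid 15-O-TBS ether
Product: 24 target
Conditions: HF·pyridine, excess pyridine, THF, 0 °C to rt
Reagents that add atoms: none
Why: Buffered fluoride desilylation frees the C15–OH of unit C without acid-induced migration of the three exocyclic alkenes.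

**Compound list**
1 | (2E,6E)-farnesyl acetate | CC(C)=CCC/C(C)=C/CC/C(C)=C/COC(C)=O | starting material
2 | (2E,6E,10E)-12-hydroxyfarnesyl acetate | OC/C(C)=C/CC/C(C)=C/CC/C(C)=C/COC(C)=O | intermediate
3 | (2E,6E,10S,11S)-10,11-epoxy-12-hydroxyfarnesyl acetate | OC[C@]1(C)O[C@H]1CC/C(C)=C/CC/C(C)=C/COC(C)=O | intermediate
4 | (2E,6E,10S,11S)-10,11-epoxy-12-(TBS-oxy)farnesyl acetate | CC(C)(C)[Si](C)(C)OC[C@]1(C)O[C@H]1CC/C(C)=C/CC/C(C)=C/COC(C)=O | intermediate
5 | (3S)-3β-hydroxy-15-(TBS-oxy)drim-8(12)-en-11-yl acetate (4α-CH2OTBS, 4β-CH3, 5α-H, 9α-H, 10β-CH3) | C=C1CC[C@H]2[C@](C)(CO[Si](C)(C)C(C)(C)C)[C@@H](O)CC[C@]2(C)[C@H]1COC(C)=O | intermediate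
6 | 3β-(phenoxythiocarbonyloxy)-15-(TBS-oxy)drim-8(12)-en-11-yl acetate | C=C1CC[C@H]2[C@](C)(CO[Si](C)(C)C(C)(C)C)[C@@H](OC(=S)Oc3ccccc3)CC[C@]2(C)[C@H]1COC(C)=O | intermediate
7 | 15-(TBS-oxy)drim-8(12)-en-11-yl acetate | C=C1CC[C@H]2[C@](C)(CO[Si](C)(C)C(C)(C)C)CCC[C@]2(C)[C@H]1COC(C)=O | intermediate
8 | 15-(TBS-oxy)drim-8(12)-en-11-ol | C=C1CC[C@H]2[C@](C)(CO[Si](C)(C)C(C)(C)C)CCC[C@]2(C)[C@H]1CO | intermediate
9 | methyl glyoxylate | COC(=O)C=O | starting material
10 | allyl acrylate | C=CC(=O)OCC=C | starting material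
11 | 4-allyl 1-methyl 2-hydroxy-3-methylidenebutanedioate (racemic) | C=C(C(=O)OCC=C)C(O)C(=O)OC | intermediate
12 | 4-allyl 1-methyl 2-(tert-butoxycarbonyloxy)-3-methylidenebutanedioate (racemic) | C=C(C(=O)OCC=C)C(OC(=O)OC(C)(C)C)C(=O)OC | intermediate
13 | 4-allyl 1-methyl (2R)-2-{[15-(TBS-oxy)drim-8(12)-en-11-yl]oxy}-3-methylidenebutanedioate | C=C1CC[C@H]2[C@](C)(CO[Si](C)(C)C(C)(C)C)CCC[C@]2(C)[C@H]1CO[C@@H](C(=O)OC)C(=C)C(=O)OCC=C | intermediate
14 | (3R)-4-methoxy-2-methylidene-4-oxo-3-{[15-(TBS-oxy)drim-8(12)-en-11-yl]oxy}butanoic acid | C=C1CC[C@H]2[C@](C)(CO[Si](C)(C)C(C)(C)C)CCC[C@]2(C)[C@H]1CO[C@@H](C(=O)OC)C(=C)C(=O)O | intermediate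
15 | potassium formate | O=C[O-].[K+] | starting material
16 | potassium (3S,4R)-3-(allyloxycarbonyl)-5-methoxy-5-oxo-4-{[15-(TBS-oxy)drim-8(12)-en-11-yl]oxy}pentanoate | C=C1CC[C@H]2[C@](C)(CO[Si](C)(C)C(C)(C)C)CCC[C@]2(C)[C@H]1CO[C@@H](C(=O)OC)[C@H](CC(=O)[O-])C(=O)OCC=C.[K+] | intermediate
17 | 2-allyl 1,3-dimethyl (1R,2S)-1-{[15-(TBS-oxy)drim-8(12)-en-11-yl]oxy}propane-1,2,3-tricarboxylate | C=C1CC[C@H]2[C@](C)(CO[Si](C)(C)C(C)(C)C)CCC[C@]2(C)[C@H]1CO[C@@H](C(=O)OC)[C@H](CC(=O)OC)C(=O)OCC=C | intermediate
18 | 2-allyl 1,3-dimethyl (1R,2S)-1-{[15-hydroxydrim-8(12)-en-11-yl]oxy}propane-1,2,3-tricarboxylate (unit A alcohol) | C=C1CC[C@H]2[C@](C)(CO)CCC[C@]2(C)[C@H]1CO[C@@H](C(=O)OC)[C@H](CC(=O)OC)C(=O)OCC=C | intermediate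
19 | TBS-protected dimer B–A: C15–O of 18 esterified by the acrylic acid 14, (1'R) in the linker | C=C1CC[C@H]2[C@](C)(COC(=O)C(=C)[C@@H](OC[C@H]3C(=C)CC[C@H]4[C@](C)(CO[Si](C)(C)C(C)(C)C)CCC[C@]34C)C(=O)OC)CCC[C@]2(C)[C@H]1CO[C@@H](C(=O)OC)[C@H](CC(=O)OC)C(=O)OCC=C | intermediate
20 | dimer B–A alcohol: 19 with free C15–OH on unit B | C=C1CC[C@H]2[C@](C)(COC(=O)C(=C)[C@@H](OC[C@H]3C(=C)CC[C@H]4[C@](C)(CO)CCC[C@]34C)C(=O)OC)CCC[C@]2(C)[C@H]1CO[C@@H](C(=O)OC)[C@H](CC(=O)OC)C(=O)OCC=C | intermediate
21 | TBS-protected trimer C–B–A bis-acrylate: C15–O of 20 esterified by 14 | C=C1CC[C@H]2[C@](C)(COC(=O)C(=C)[C@@H](OC[C@H]3C(=C)CC[C@H]4[C@](C)(COC(=O)C(=C)[C@@H](OC[C@H]5C(=C)CC[C@H]6[C@](C)(CO[Si](C)(C)C(C)(C)C)CCC[C@]56C)C(=O)OC)CCC[C@]34C)C(=O)OC)CCC[C@]2(C)[C@H]1CO[C@@H](C(=O)OC)[C@H](CC(=O)OC)C(=O)OCC=C | intermediate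
22 | trimer diacid: units B and C are (1'R,2'S)-isocitrates with free CH2CO2H, unit A keeps its allyl ester, unit C its TBS ether | C=C1CC[C@H]2[C@](C)(COC(=O)[C@@H](CC(=O)O)[C@@H](OC[C@H]3C(=C)CC[C@H]4[C@](C)(COC(=O)[C@@H](CC(=O)O)[C@@H](OC[C@H]5C(=C)CC[C@H]6[C@](C)(CO[Si](C)(C)C(C)(C)C)CCC[C@]56C)C(=O)OC)CCC[C@]34C)C(=O)OC)CCC[C@]2(C)[C@H]1CO[C@@H](C(=O)OC)[C@H](CC(=O)OC)C(=O)OCC=C | intermediate
23 | trimer triacid 15-O-TBS ether (silylated at C15–O of unit C) | C=C1CC[C@H]2[C@](C)(COC(=O)[C@@H](CC(=O)O)[C@@H](OC[C@H]3C(=C)CC[C@H]4[C@](C)(COC(=O)[C@@H](CC(=O)O)[C@@H](OC[C@H]5C(=C)CC[C@H]6[C@](C)(CO[Si](C)(C)C(C)(C)C)CCC[C@]56C)C(=O)OC)CCC[C@]34C)C(=O)OC)CCC[C@]2(C)[C@H]1CO[C@@H](C(=O)OC)[C@H](CC(=O)OC)C(=O)O | intermediate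
24 | target | C=C1CC[C@H]2[C@](C)(COC(=O)[C@@H](CC(=O)O)[C@@H](OC[C@H]3C(=C)CC[C@H]4[C@](C)(COC(=O)[C@@H](CC(=O)O)[C@@H](OC[C@H]5C(=C)CC[C@H]6[C@](C)(CO)CCC[C@]56C)C(=O)OC)CCC[C@]34C)C(=O)OC)CCC[C@]2(C)[C@H]1CO[C@@H](C(=O)OC)[C@H](CC(=O)OC)C(=O)O | target

**Totals**
Total step count: 19. Longest linear sequence: 16 steps (1–7, 10, 12–19).

**The three steps most likely to fail**

Step 17 carries three risks. Two radical additions must both end in anti-selective hydrogen transfer. Each C2' radical could instead close a seven-membered ring onto the nearby exocyclic alkene. Minor diastereomers of a large diacid are also hard to remove. The fallback sets out from 21 and comes back at 22. It replaces the radical by a polar carboxyl-anion equivalent. Nitromethane is added to both acrylates (1,1,3,3-tetramethylguanidine, 20 mol%, MeCN, 0 °C), and each C2' is set by protonation of the enolate under the same A(1,3) bias. This gives the bis(2-nitroethyl) trimer F1. Its two primary nitro groups are then oxidised to carboxylic acids with NaNO2 and AcOH in DMSO at 35 °C, which gives 22.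

Step 10 may be slow, because an aliphatic alkoxide may be too poor a partner for the allylic ammonium ion, and the facial selectivity is untested for a glyoxylate-derived carbonate. The fallback sets out from 8 and comes back at 13. It forms the C–O bond by carbene insertion.
- Commercial 4-methyl hydrogen itaconate is O-alkylated (allyl bromide, K2CO3, DMF) to 1-allyl 4-methyl 2-methylidenebutanedioate F2.
- Diazo transfer (4-acetamidobenzenesulfonyl azide, 1,8-diazabicyclo[5.4.0]undec-7-ene, MeCN, 0 °C) gives 4-allyl 1-methyl 2-diazo-3-methylidenebutanedioate F3.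
- Freshly made F3 is added slowly to 8 with Rh2(O2CCPh3)4 (1 mol%) and 3,3'-bis(2,4,6-triisopropylphenyl)-1,1'-binaphthyl-2,2'-diyl hydrogen phosphate (5 mol%, with the enantiomer chosen to give 13) in CH2Cl2 at −20 °C.
- O–H insertion at the carbene carbon, with the phosphoric acid steering the proton shift, gives 13, which is separated from its C1' epimer.

Step 14 is the first acylation of a neopentyl alcohol by a bulky acid, and step 16 repeats it on a larger scale. The fallback sets out from 18 and comes back at 19. It makes the ester with a small acyl donor and uses the ether bond as the fragment coupling.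
- 18 is acylated with acryloyl chloride and Et3N in CH2Cl2 at 0 °C to give the unit A 15-O-acrylate F4.
- A Morita–Baylis–Hillman reaction with 9 (1,4-diazabicyclo[2.2.2]octane, dioxane) gives the unit A 15-O-[2-(1-hydroxy-2-methoxy-2-oxoethyl)acrylate] F5.
- Boc2O with catalytic 4-(dimethylamino)pyridine gives the corresponding tert-butyl carbonate F6.
- F6 is etherified with 8 under the conditions of step 10 to give 19.

**Further compounds**
F1 | step 17 | bis(2-nitroethyl) trimer: 21 with each linker C(=CH2) converted into (2'S)-CH(CH2CH2NO2) | C=C1CC[C@H]2[C@](C)(COC(=O)[C@@H](CC[N+](=O)[O-])[C@@H](OC[C@H]3C(=C)CC[C@H]4[C@](C)(COC(=O)[C@@H](CC[N+](=O)[O-])[C@@H](OC[C@H]5C(=C)CC[C@H]6[C@](C)(CO[Si](C)(C)C(C)(C)C)CCC[C@]56C)C(=O)OC)CCC[C@]34C)C(=O)OC)CCC[C@]2(C)[C@H]1CO[C@@H](C(=O)OC)[C@H](CC(=O)OC)C(=O)OCC=C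
F2 | step 10 | 1-allyl 4-methyl 2-methylidenebutanedioate | C=C(CC(=O)OC)C(=O)OCC=C
F3 | step 10 | 4-allyl 1-methyl 2-diazo-3-methylidenebutanedioate | C=C(C(=O)OCC=C)C(=[N+]=[N-])C(=O)OC
F4 | step 14 | unit A 15-O-acrylate | C=C1CC[C@H]2[C@](C)(COC(=O)C=C)CCC[C@]2(C)[C@H]1CO[C@@H](C(=O)OC)[C@H](CC(=O)OC)C(=O)OCC=C
F5 | step 14 | unit A 15-O-[2-(1-hydroxy-2-methoxy-2-oxoethyl)acrylate] (both carbinol epimers) | C=C1CC[C@H]2[C@](C)(COC(=O)C(=C)C(O)C(=O)OC)CCC[C@]2(C)[C@H]1CO[C@@H](C(=O)OC)[C@H](CC(=O)OC)C(=O)OCC=C
F6 | step 14 | tert-butyl carbonate of F5 (both epimers) | C=C1CC[C@H]2[C@](C)(COC(=O)C(=C)C(OC(=O)OC(C)(C)C)C(=O)OC)CCC[C@]2(C)[C@H]1CO[C@@H](C(=O)OC)[C@H](CC(=O)OC)C(=O)OCC=C
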